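**Retrosynthetic overview**
1. The target comes from a protected coumarin by desilylation and ketal hydrolysis; its pyranone ring (O1–C2, C3=C4) is closed last from a salicylaldehyde with Ph3P=C=C=O (phenol addition, then intramolecular Wittig reaction).
2. The route rests on the benzene ring C4a–C5–C6–C7–C8–C8a, which carries three different oxygens (C5–OH, C7–O-allyl, C8a–O1) and carbon at C4a. It is built by benzannulation of a 3-alkoxycyclobutenone (gives C6, C7–O, C8, C8a–O) with a siloxyalkyne (gives C4a with masked C4, and C5–O), forming C4a–C8a, C5–C6 and C8–C8a.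
3. The cyclobutenone comes from the protected side-chain alcohol and 3-ethoxycyclobutenone by alkoxy exchange; the siloxyalkyne comes from 3,3-diethoxypropyne by acetylide oxidation and O-silylation.
4. The side chain comes from two Negishi carboaluminations (C7′ and C3′ methyl groups, both olefins E) around an alkylzinc–alkenyl iodide coupling (C5′–C6′), starting from an acetylide/epoxide union (C7′–C8′) on an L-threonate ester (C9′ and C10′ from the chiral pool, C11′ by Grignard addition).
5. Ring order: protecting dioxolane (step 2), benzene ring (step 13), pyranone ring (step 15).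

Key step: step 13

Assumption: ester 1 (methyl 3,4-O-isopropylidene-L-threonate, derived from L-ascorbic acid) is taken as a purchasable chiral-pool compound.
Notation: side-chain carbons are C1′ (OCH2) to C11′ (CMe2OH); Q is the protected side-chain group (2E,6E,9S)-9-[(tert-butyldimethylsilyl)oxy]-3,7-dimethyl-9-[(4R)-2,2,5,5-tetramethyl-1,3-dioxolan-4-yl]nona-2,6-dien-1-yl. The masked formyl group is carried as the diethyl acetal because the corresponding alkyne is a stock chemical.

**Step 1**
Reactants: 1 methyl 3,4-O-isopropylidene-L-threonate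
Product: 2 (1R)-1-[(4S)-2,2-dimethyl-1,3-dioxolan-4-yl]-2-methylpropane-1,2-diol
Conditions: MeMgBr (4 equiv), THF, 0 °C → rt; aq. NH4Cl
Reagents that add atoms: methylmagnesium bromide, C[Mg]Br
Why: Double Grignard addition to the ester (one equivalent is spent on the free hydroxyl) should give the tertiary carbinol C11′ with both methyl groups, while C9′ and C10′ come unchanged from the chiral pool because the α-alkoxide blocks enolisation.

**Step 2**
Reactants: 2 diol
Product: 3 (4R)-4-[(4S)-2,2-dimethyl-1,3-dioxolan-4-yl]-2,2,5,5-tetramethyl-1,3-dioxolane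
Conditions: Me2C(OMe)2 (3 equiv), camphorsulfonic acid (5 mol %), CH2Cl2, rt
Reagents that add atoms: 2,2-dimethoxypropane, COC(C)(C)OC
Why: Acid-catalysed transketalisation should tie the 10′,11′-diol into a dioxolane, the bis-dioxolane being the only arrangement that holds all four oxygens in five-membered ketals.

**Step 3**
Reactants: 3 bis-dioxolane
Product: 4 (1S)-1-[(4R)-2,2,5,5-tetramethyl-1,3-dioxolan-4-yl]ethane-1,2-diol
Conditions: AcOH–H2O (3:1), rt, stopped when 3 is consumed
Reagents that add atoms: none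
Why: Selective ketal hydrolysis should remove the monosubstituted terminal dioxolane first, since ring opening of the 4,5,5-trisubstituted dioxolane is retarded by the gem-dialkyl effect, the usual preference for terminal over internal isopropylidene groups.

**Step 4**
Reactants: 4 diol
Product: 6 (4R)-2,2,5,5-tetramethyl-4-[(2S)-oxiran-2-yl]-1,3-dioxolane, via primary tosylate 5 (not isolated)
Conditions: NaH (2.5 equiv), THF, 0 °C; 1-(p-toluenesulfonyl)imidazole (1.05 equiv), 0 °C → rt
Reagents that add atoms: none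
Why: Selective sulfonylation of the primary hydroxyl followed by intramolecular Williamson closure by the C9′ alkoxide should give the terminal epoxide with C9′ unchanged, because its C–O bond is not broken.

**Step 5**
Reactants: 6 epoxide
Product: 7 (1S)-1-[(4R)-2,2,5,5-tetramethyl-1,3-dioxolan-4-yl]but-3-yn-1-ol
Conditions: LiC≡CH·H2NCH2CH2NH2 (2 equiv), DMSO, rt; H2O
Reagents that add atoms: lithium acetylide–ethane-1,2-diamine complex, [Li]C#C.NCCN
Why: SN2 opening of the terminal epoxide by acetylide at the unhindered CH2 should form C7′–C8′ and leave C9′ untouched.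

**Step 6**
Reactants: 7 homopropargylic alcohol
Product: 8 tert-butyldimethyl{[(1S)-1-[(4R)-2,2,5,5-tetramethyl-1,3-dioxolan-4-yl]but-3-yn-1-yl]oxy}silane
Conditions: TBSOTf (1.3 equiv), 2,6-lutidine (2 equiv), CH2Cl2, −20 → 0 °C
Reagents that add atoms: tert-butyldimethylsilyl trifluoromethanesulfonate, CC(C)(C)[Si](C)(C)OS(=O)(=O)C(F)(F)F
Why: Silylation with the silyl triflate should protect the hindered secondary hydroxyl, which would otherwise quench the organometallic reagents and the ketene of later steps.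

**Step 7**
Reactants: 8 silyl ether alkyne
Product: 10 tert-butyl{[(1S,3E)-4-iodo-3-methyl-1-[(4R)-2,2,5,5-tetramethyl-1,3-dioxolan-4-yl]but-3-en-1-yl]oxy}dimethylsilane, via alkenylalane 9 (not isolated)
Conditions: Me3Al (3 equiv), Cp2ZrCl2 (0.25 equiv), CH2Cl2, 0 °C → rt; I2 (1.5 equiv), THF, −30 → 0 °C; aq. NaHCO3
Reagents that add atoms: trimethylaluminium, C[Al](C)C; iodine, II
Why: Negishi carboalumination adds methyl and aluminium syn across the terminal alkyne with methyl on the internal carbon (C7′), and iodinolysis with retention should give the E alkenyl iodide.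

**Step 8**
Reactants: 10 alkenyl iodide; 11 (4-bromobut-1-yn-1-yl)trimethylsilane
Product: 13 tert-butyldimethyl{[(1S,3E)-3-methyl-1-[(4R)-2,2,5,5-tetramethyl-1,3-dioxolan-4-yl]-8-(trimethylsilyl)oct-3-en-7-yn-1-yl]oxy}silane, via alkylzinc bromide 12 (not isolated)
Conditions: 11 (1.5 equiv), Zn dust, LiCl, THF, 50 °C; then 10, PdCl2(dppf) (5 mol %), THF, rt → 40 °C
Reagents that add atoms: none
Why: Negishi cross-coupling of the primary homopropargylzinc reagent with the alkenyl iodide (oxidative addition to zerovalent palladium, transmetalation, reductive elimination) should form C5′–C6′ with retention of the E geometry.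

**Step 9**
Reactants: 13 silylated enyne
Product: 14 tert-butyldimethyl{[(1S,3E)-3-methyl-1-[(4R)-2,2,5,5-tetramethyl-1,3-dioxolan-4-yl]oct-3-en-7-yn-1-yl]oxy}silane
Conditions: K2CO3 (0.5 equiv), MeOH, rt
Reagents that add atoms: none
Why: Methoxide-mediated protodesilylation should cleave only the alkynyl C–Si bond, the alkyl silyl ether and the ketal being inert to K2CO3 in methanol.

**Step 10**
Reactants: 14 terminal enyne
Product: 17 Q–OH, (2E,6E,9S)-9-[(tert-butyldimethylsilyl)oxy]-3,7-dimethyl-9-[(4R)-2,2,5,5-tetramethyl-1,3-dioxolan-4-yl]nona-2,6-dien-1-ol, via dienylalane 15 (not isolated), via lithium alanate 16 (not isolated)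
Conditions: Me3Al (3 equiv), Cp2ZrCl2 (0.3 equiv), CH2Cl2, 0 °C → rt; evaporate, hexane; nBuLi, THF, −78 → 0 °C; (CH2O)n, rt
Reagents that add atoms: trimethylaluminium, C[Al](C)C; paraformaldehyde (as formaldehyde), C=O
Why: A second Negishi carboalumination places methyl on C3′ syn to aluminium on C2′, and hydroxymethylation of the derived alanate with formaldehyde proceeds with retention, which should give the 2E allylic alcohol directly.

**Step 11**
Reactants: 17 side-chain alcohol; 18 3-ethoxycyclobut-2-en-1-one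
Product: 19 3-(Q-oxy)cyclobut-2-en-1-one
Conditions: 18 (4 equiv), pyridinium p-toluenesulfonate (0.1 equiv), benzene, 5 Å sieves, 45 °C
Reagents that add atoms: none
Why: Acid-catalysed alkoxy exchange of a vinylogous ester (addition of the alcohol at C3 of the protonated enone, loss of ethanol), as in transesterification of squarate esters, should be driven by excess 18 and removal of ethanol at a temperature well below cyclobutenone ring opening.

**Step 12**
Reactants: 20 3,3-diethoxyprop-1-yne
Product: 23 [(3,3-diethoxyprop-1-yn-1-yl)oxy]tri(propan-2-yl)silane, via lithium acetylide 21 (not isolated), via lithium ynolate 22 (not isolated)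
Conditions: nBuLi, THF, −78 °C; LiOOtBu (from tBuOOH and LiN(SiMe3)2, THF, −78 °C), −78 → 0 °C; iPr3SiOTf, −78 → 0 °C; Et3N-treated silica
Reagents that add atoms: lithium tert-butyl peroxide, [Li]OOC(C)(C)C; triisopropylsilyl trifluoromethanesulfonate, CC(C)[Si](C(C)C)(C(C)C)OS(=O)(=O)C(F)(F)F
Why: Oxygen transfer from the lithium peroxide to the acetylide should give the ynolate, which the bulky silyl triflate traps on oxygen; β-loss of ethoxide from the ynolate would need a cumulenone and is not expected.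

**Step 13**
Reactants: 19 3-(Q-oxy)cyclobutenone; 23 siloxyalkyne
Product: 28 2-(diethoxymethyl)-5-(Q-oxy)-3-[(triisopropylsilyl)oxy]phenol, via vinylketene 24 (not isolated), via vinylcyclobutenone 25 (not isolated), via dienylketene 26 (not isolated), via cyclohexadienone 27 (not isolated)
Conditions: 23 (2 equiv), toluene (0.5 M), 90 °C then 110 °C, base-washed sealed tube
Reagents that add atoms: none
Why: Proposed new method: thermal four-electron ring opening of the 3-alkoxycyclobutenone 19 should give the 3-alkoxy vinylketene 24, which adds siloxyalkyne 23 in a [2+2] cycloaddition to 4-vinylcyclobutenone 25; a second four-electron opening gives dienylketene 26, six-electron electrocyclisation gives dienone 27 and enolisation gives phenol 28. The closest known reaction type is the Danheiser benzannulation of 3-alkyl- and 3-arylcyclobutenones with siloxyalkynes, and thermal opening of alkoxy-substituted cyclobutenones is familiar from squarate-derived cyclobutenones, but a 4-unsubstituted 3-(allyloxy)cyclobutenone has not served as the ketene source. The benzene ring, the only ring formed, closes by thermal disrotatory 6π electrocyclisation of the dienylketene between the ketene carbon (later C8a) and the terminal methylene (later C8), after C4a–C8a and C5–C6 were made in the [2+2] event. No stereocentre is formed and C9′ and C10′ are remote from all reacting centres. Regiocontrol is needed in the [2+2] step and comes from the polarisation of 23, whose acetal-bearing carbon (β to oxygen, nucleophilic) bonds to the electrophilic ketene carbon, so that the masked formyl carbon ends between the free phenol and the silyl ether with the chain oxygen para to it. Chemoselectivity is needed against [3,3] rearrangement of the allyl vinylogous ester and against capture of the ketene by the C2′=C3′ olefin, and an excess of the electron-rich alkyne at no more than 110 °C should secure it.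

**Step 14**
Reactants: 28 acetal phenol
Product: 29 2-hydroxy-4-(Q-oxy)-6-[(triisopropylsilyl)oxy]benzaldehyde
Conditions: pyridinium p-toluenesulfonate (0.1 equiv), acetone–H2O (10:1), rt
Reagents that add atoms: water, O
Why: Acetal hydrolysis should be very fast here because three ortho/para oxygen donors stabilise the benzylic oxocarbenium ion, so the silyl ethers and the hindered ketal are not touched.

**Step 15**
Reactants: 29 salicylaldehyde; 30 Ph3P=C=C=O (ketenylidenetriphenylphosphorane)
Product: 32 7-(Q-oxy)-5-[(triisopropylsilyl)oxy]-2H-chromen-2-one, via ester ylide 31 (not isolated)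
Conditions: 30 (1.3 equiv), toluene, 100 °C
Reagents that add atoms: none
Why: The phenol O–H adds across the ketenylidene ylide to give an aryl ester ylide, which should close the pyranone ring by intramolecular Wittig reaction with the ortho formyl group, the ring enforcing the cis C3=C4 bond.

**Step 16**
Reactants: 32 protected coumarin
Product: 33 5-hydroxy-7-{[(2E,6E,9S)-9-hydroxy-3,7-dimethyl-9-[(4R)-2,2,5,5-tetramethyl-1,3-dioxolan-4-yl]nona-2,6-dien-1-yl]oxy}-2H-chromen-2-one
Conditions: Bu4NF (4 equiv), AcOH (4 equiv), THF, rt → 40 °C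
Reagents that add atoms: none
Why: Fluoride-mediated desilylation should cleave both the aryl triisopropylsilyl ether and the secondary alkyl silyl ether, the acetic acid buffering the phenoxide so that the lactone is not opened.

**Step 17**
Reactants: 33 ketal-protected coumarin
Product: 34 5-hydroxy-7-{[(2E,6E,9S,10R)-9,10,11-trihydroxy-3,7,11-trimethyldodeca-2,6-dien-1-yl]oxy}-2H-chromen-2-one
Conditions: 1 M HCl (aq)–THF (1:3), rt
Reagents that add atoms: none
Why: Acid-catalysed ketal hydrolysis breaks only the ketal C–O bonds, so C9′ and C10′ keep their configuration, and dilute acid at room temperature should spare the allylic aryl ether and the trisubstituted olefins.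

**Compound list**
1 | methyl (2R)-2-[(4S)-2,2-dimethyl-1,3-dioxolan-4-yl]-2-hydroxyacetate (methyl 3,4-O-isopropylidene-L-threonate) | COC(=O)[C@H](O)[C@@H]1COC(C)(C)O1 | starting material
2 | (1R)-1-[(4S)-2,2-dimethyl-1,3-dioxolan-4-yl]-2-methylpropane-1,2-diol | CC(C)(O)[C@H](O)[C@@H]1COC(C)(C)O1 | intermediate
3 | (4R)-4-[(4S)-2,2-dimethyl-1,3-dioxolan-4-yl]-2,2,5,5-tetramethyl-1,3-dioxolane | CC1(C)OC(C)(C)O[C@@H]1[C@@H]2COC(C)(C)O2 | intermediate
4 | (1S)-1-[(4R)-2,2,5,5-tetramethyl-1,3-dioxolan-4-yl]ethane-1,2-diol | CC1(C)OC(C)(C)O[C@@H]1[C@@H](O)CO | intermediate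
5 | (2S)-2-hydroxy-2-[(4R)-2,2,5,5-tetramethyl-1,3-dioxolan-4-yl]ethyl 4-methylbenzenesulfonate (present as its sodium alkoxide) | CC1(C)OC(C)(C)O[C@@H]1[C@@H](O)COS(=O)(=O)c2ccc(C)cc2 | intermediate
6 | (4R)-2,2,5,5-tetramethyl-4-[(2S)-oxiran-2-yl]-1,3-dioxolane | CC1(C)OC(C)(C)O[C@@H]1[C@@H]2CO2 | intermediate
7 | (1S)-1-[(4R)-2,2,5,5-tetramethyl-1,3-dioxolan-4-yl]but-3-yn-1-ol | CC1(C)OC(C)(C)O[C@@H]1[C@@H](O)CC#C | intermediate
8 | tert-butyldimethyl{[(1S)-1-[(4R)-2,2,5,5-tetramethyl-1,3-dioxolan-4-yl]but-3-yn-1-yl]oxy}silane | C#CC[C@H](O[Si](C)(C)C(C)(C)C)[C@H]1OC(C)(C)OC1(C)C | intermediate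
9 | [(1E,4S)-4-[(tert-butyldimethylsilyl)oxy]-2-methyl-4-[(4R)-2,2,5,5-tetramethyl-1,3-dioxolan-4-yl]but-1-en-1-yl]dimethylalumane | C[Al](C)/C=C(\C)C[C@H](O[Si](C)(C)C(C)(C)C)[C@H]1OC(C)(C)OC1(C)C | intermediate
10 | tert-butyl{[(1S,3E)-4-iodo-3-methyl-1-[(4R)-2,2,5,5-tetramethyl-1,3-dioxolan-4-yl]but-3-en-1-yl]oxy}dimethylsilane | I/C=C(\C)C[C@H](O[Si](C)(C)C(C)(C)C)[C@H]1OC(C)(C)OC1(C)C | intermediate
11 | (4-bromobut-1-yn-1-yl)trimethylsilane | C[Si](C)(C)C#CCCBr | starting material
12 | bromo[4-(trimethylsilyl)but-3-yn-1-yl]zinc | C[Si](C)(C)C#CCC[Zn]Br | intermediate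
13 | tert-butyldimethyl{[(1S,3E)-3-methyl-1-[(4R)-2,2,5,5-tetramethyl-1,3-dioxolan-4-yl]-8-(trimethylsilyl)oct-3-en-7-yn-1-yl]oxy}silane | C[Si](C)(C)C#CCC/C=C(\C)C[C@H](O[Si](C)(C)C(C)(C)C)[C@H]1OC(C)(C)OC1(C)C | intermediate
14 | tert-butyldimethyl{[(1S,3E)-3-methyl-1-[(4R)-2,2,5,5-tetramethyl-1,3-dioxolan-4-yl]oct-3-en-7-yn-1-yl]oxy}silane | C#CCC/C=C(\C)C[C@H](O[Si](C)(C)C(C)(C)C)[C@H]1OC(C)(C)OC1(C)C | intermediate
15 | [(1E,5E,8S)-8-[(tert-butyldimethylsilyl)oxy]-2,6-dimethyl-8-[(4R)-2,2,5,5-tetramethyl-1,3-dioxolan-4-yl]octa-1,5-dien-1-yl]dimethylalumane | C[Al](C)/C=C(\C)CC/C=C(\C)C[C@H](O[Si](C)(C)C(C)(C)C)[C@H]1OC(C)(C)OC1(C)C | intermediate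
16 | lithium butyl[(1E,5E,8S)-8-[(tert-butyldimethylsilyl)oxy]-2,6-dimethyl-8-[(4R)-2,2,5,5-tetramethyl-1,3-dioxolan-4-yl]octa-1,5-dien-1-yl]dimethylalanate | [Li+].CCCC[Al-](C)(C)/C=C(\C)CC/C=C(\C)C[C@H](O[Si](C)(C)C(C)(C)C)[C@H]1OC(C)(C)OC1(C)C | intermediate
17 | Q–OH, (2E,6E,9S)-9-[(tert-butyldimethylsilyl)oxy]-3,7-dimethyl-9-[(4R)-2,2,5,5-tetramethyl-1,3-dioxolan-4-yl]nona-2,6-dien-1-ol | OC/C=C(\C)CC/C=C(\C)C[C@H](O[Si](C)(C)C(C)(C)C)[C@H]1OC(C)(C)OC1(C)C | intermediate
18 | 3-ethoxycyclobut-2-en-1-one | CCOC1=CC(=O)C1 | starting material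
19 | 3-(Q-oxy)cyclobut-2-en-1-one | O=C1C=C(OC/C=C(\C)CC/C=C(\C)C[C@H](O[Si](C)(C)C(C)(C)C)[C@H]2OC(C)(C)OC2(C)C)C1 | intermediate
20 | 3,3-diethoxyprop-1-yne | CCOC(OCC)C#C | starting material
21 | (3,3-diethoxyprop-1-yn-1-yl)lithium | CCOC(OCC)C#C[Li] | intermediate
22 | lithium 3,3-diethoxyprop-1-yn-1-olate | CCOC(OCC)C#C[O-].[Li+] | intermediate
23 | [(3,3-diethoxyprop-1-yn-1-yl)oxy]tri(propan-2-yl)silane | CCOC(OCC)C#CO[Si](C(C)C)(C(C)C)C(C)C | intermediate
24 | 3-(Q-oxy)buta-1,3-dien-1-one (vinylketene) | O=C=CC(=C)OC/C=C(\C)CC/C=C(\C)C[C@H](O[Si](C)(C)C(C)(C)C)[C@H]1OC(C)(C)OC1(C)C | intermediate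
25 | 2-(diethoxymethyl)-4-[1-(Q-oxy)ethenyl]-3-[(triisopropylsilyl)oxy]cyclobut-2-en-1-one (C4 configuration not defined) | CCOC(OCC)C1=C(O[Si](C(C)C)(C(C)C)C(C)C)C(C(=C)OC/C=C(\C)CC/C=C(\C)C[C@H](O[Si](C)(C)C(C)(C)C)[C@H]2OC(C)(C)OC2(C)C)C1=O | intermediate
26 | (3E)-2-(diethoxymethyl)-5-(Q-oxy)-3-[(triisopropylsilyl)oxy]hexa-1,3,5-trien-1-one (ketene and alkoxyvinyl groups cis) | CCOC(OCC)C(=C=O)/C(O[Si](C(C)C)(C(C)C)C(C)C)=C\C(=C)OC/C=C(\C)CC/C=C(\C)C[C@H](O[Si](C)(C)C(C)(C)C)[C@H]1OC(C)(C)OC1(C)C | intermediate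
27 | 2-(diethoxymethyl)-5-(Q-oxy)-3-[(triisopropylsilyl)oxy]cyclohexa-2,4-dien-1-one | CCOC(OCC)C1=C(O[Si](C(C)C)(C(C)C)C(C)C)C=C(OC/C=C(\C)CC/C=C(\C)C[C@H](O[Si](C)(C)C(C)(C)C)[C@H]2OC(C)(C)OC2(C)C)CC1=O | intermediate
28 | 2-(diethoxymethyl)-5-(Q-oxy)-3-[(triisopropylsilyl)oxy]phenol | CCOC(OCC)c1c(O)cc(OC/C=C(\C)CC/C=C(\C)C[C@H](O[Si](C)(C)C(C)(C)C)[C@H]2OC(C)(C)OC2(C)C)cc1O[Si](C(C)C)(C(C)C)C(C)C | intermediate
29 | 2-hydroxy-4-(Q-oxy)-6-[(triisopropylsilyl)oxy]benzaldehyde | O=Cc1c(O)cc(OC/C=C(\C)CC/C=C(\C)C[C@H](O[Si](C)(C)C(C)(C)C)[C@H]2OC(C)(C)OC2(C)C)cc1O[Si](C(C)C)(C(C)C)C(C)C | intermediate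
30 | ketenylidenetriphenylphosphorane, Ph3P=C=C=O | O=C=C=P(c1ccccc1)(c1ccccc1)c1ccccc1 | starting material
31 | 2-formyl-5-(Q-oxy)-3-[(triisopropylsilyl)oxy]phenyl (triphenylphosphoranylidene)acetate | O=Cc1c(OC(=O)C=P(c2ccccc2)(c2ccccc2)c2ccccc2)cc(OC/C=C(\C)CC/C=C(\C)C[C@H](O[Si](C)(C)C(C)(C)C)[C@H]2OC(C)(C)OC2(C)C)cc1O[Si](C(C)C)(C(C)C)C(C)C | intermediate
32 | 7-(Q-oxy)-5-[(triisopropylsilyl)oxy]-2H-chromen-2-one | O=c1ccc2c(O[Si](C(C)C)(C(C)C)C(C)C)cc(OC/C=C(\C)CC/C=C(\C)C[C@H](O[Si](C)(C)C(C)(C)C)[C@H]3OC(C)(C)OC3(C)C)cc2o1 | intermediate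
33 | 5-hydroxy-7-{[(2E,6E,9S)-9-hydroxy-3,7-dimethyl-9-[(4R)-2,2,5,5-tetramethyl-1,3-dioxolan-4-yl]nona-2,6-dien-1-yl]oxy}-2H-chromen-2-one | O=c1ccc2c(O)cc(OC/C=C(\C)CC/C=C(\C)C[C@H](O)[C@H]3OC(C)(C)OC3(C)C)cc2o1 | intermediate
34 | 5-hydroxy-7-{[(2E,6E,9S,10R)-9,10,11-trihydroxy-3,7,11-trimethyldodeca-2,6-dien-1-yl]oxy}-2H-chromen-2-one | C/C(=C\COc1cc(O)c2ccc(=O)oc2c1)CC/C=C(\C)C[C@H](O)[C@@H](O)C(C)(C)O | target

**Step count**
Total: 17 steps. Longest linear sequence: 16 steps (steps 1–11, then 13–17); step 12 is a one-step branch.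

**Steps most likely to fail**

Step 13 (proposed new method). The vinylogous-ester cyclobutenone may open too slowly. At the temperature then needed, the allyl vinyl ether unit may undergo [3,3] rearrangement, the ketene may be captured by the C2′=C3′ double bond or may acylate phenol already formed, and the propargylic acetal of the alkyne may ionise on traces of acid. The fallback gives up the ring construction and uses only known reactions. It sets out from 17, which is etherified under Mitsunobu conditions (PPh3, DIAD, THF, 0 °C) with purchasable 2,4,6-trihydroxybenzaldehyde at its most acidic, non-chelated 4-hydroxyl to give 2,6-dihydroxy-4-(Q-oxy)benzaldehyde F1. Because F1 has a symmetrically substituted aryl ring, either ortho hydroxyl may add to one equivalent of 30 (toluene, 100 °C), and the resulting ester ylide F2 should close by intramolecular Wittig reaction to 5-hydroxy-7-(Q-oxy)-2H-chromen-2-one F3. Bu4NF/AcOH then removes the alkyl silyl ether, and the sequence comes back to the route at 33.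

Step 11. Acid may ionise the primary allylic C–O bond of 17 or of 19 (allylic transposition, elimination), the exchange may stall if ethanol is not removed, and the strained enone may oligomerise. The fallback sets out from 18, which is hydrolysed with dilute aqueous HCl to 3-hydroxycyclobut-2-en-1-one F4 (the enol of cyclobutane-1,3-dione, a vinylogous acid to be used at once). Mitsunobu O-alkylation of F4 with 17 (PPh3, DIAD, THF, −20 → 0 °C) forms the enol ether under neutral conditions and comes back at 19.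

Step 17. Hydrolysis of the hindered tetramethyl ketal may be slower than acid-induced ionisation of the allylic aryl ether, with loss of the side chain as an allyl cation. The fallback sets out from 17 and removes the protecting groups before the ether is made. Bu4NF gives (2E,6E,9S)-3,7-dimethyl-9-[(4R)-2,2,5,5-tetramethyl-1,3-dioxolan-4-yl]nona-2,6-diene-1,9-diol F5. Aqueous AcOH (4:1, 45 °C) then hydrolyses the ketal at the stage of the far less ionisable allylic alcohol to (2E,6E,9S,10R)-3,7,11-trimethyldodeca-2,6-diene-1,9,10,11-tetrol F6. A Mitsunobu reaction (PPh3, DIAD, THF, 0 °C), selective for the primary allylic hydroxyl, with purchasable 5,7-dihydroxycoumarin at its more acidic and less hindered 7-hydroxyl comes back to the route at 34. The price is a choice between the two phenols that the main route avoids.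

**Further compounds**
F1 | step 13 | 2,6-dihydroxy-4-(Q-oxy)benzaldehyde | O=Cc1c(O)cc(OC/C=C(\C)CC/C=C(\C)C[C@H](O[Si](C)(C)C(C)(C)C)[C@H]2OC(C)(C)OC2(C)C)cc1O
F2 | step 13 | 2-formyl-3-hydroxy-5-(Q-oxy)phenyl (triphenylphosphoranylidene)acetate | O=Cc1c(O)cc(OC/C=C(\C)CC/C=C(\C)C[C@H](O[Si](C)(C)C(C)(C)C)[C@H]2OC(C)(C)OC2(C)C)cc1OC(=O)C=P(c1ccccc1)(c1ccccc1)c1ccccc1
F3 | step 13 | 5-hydroxy-7-(Q-oxy)-2H-chromen-2-one | O=c1ccc2c(O)cc(OC/C=C(\C)CC/C=C(\C)C[C@H](O[Si](C)(C)C(C)(C)C)[C@H]3OC(C)(C)OC3(C)C)cc2o1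
F4 | step 11 | 3-hydroxycyclobut-2-en-1-one | O=C1CC(O)=C1
F5 | step 17 | (2E,6E,9S)-3,7-dimethyl-9-[(4R)-2,2,5,5-tetramethyl-1,3-dioxolan-4-yl]nona-2,6-diene-1,9-diol | OC/C=C(\C)CC/C=C(\C)C[C@H](O)[C@H]1OC(C)(C)OC1(C)C
F6 | step 17 | (2E,6E,9S,10R)-3,7,11-trimethyldodeca-2,6-diene-1,9,10,11-tetrol | OC/C=C(\C)CC/C=C(\C)C[C@H](O)[C@@H](O)C(C)(C)O
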